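**Retrosynthetic overview**
- Target ⇐ removal of three MOM ethers ⇐ C8–CH2 bond made by nickel-catalysed radical coupling of an 8-bromoflavanone with (S)-2-(oxiran-2-yl)propan-2-ol (from methyl (S)-glycidate and MeMgBr; this sets the side-chain S centre from the chiral pool).
- Key disconnection C2–C1′: enantioconvergent decarboxylative radical arylation of a racemic 4-oxochroman-2-carboxylic acid with MOM-protected 4-iodophenol; one event brings in ring B and sets 2S.
- Ring C is the only ring that is built: an ortho-lithiated phenoxide opens maleic anhydride and the phenoxide closes the pyranone by oxa-Michael addition.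
- Ring A (from resorcinol): bis-MOM ether, ortho-lithiation/prenylation between the ethers, meta C–H borylation/oxidation to the one free OH (the future O1), double ortho-bromination. The two bromine positions are equivalent by symmetry, so the 6-prenyl/8-alkyl pattern cannot come out the other way round.
- Ring order: rings A and B are bought (resorcinol, 4-iodophenol); ring C is closed in step 5.

Assumption: MOMCl, NBS, B2pin2, H2O2 and MeMgBr are taken as reagents, and the ligand antipode in step 7 is the one that a first screen shows to give 2S.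

**Route**

Step 1
Reactants: 1 resorcinol
Product: 2 1,3-bis(methoxymethoxy)benzene
Conditions: NaH (2.3 equiv), MOMCl (2.3 equiv), DMF, 0 °C → rt
Reagents that add atoms: chloromethyl methyl ether COCCl
Why: Williamson-type O-alkylation of the bis-phenoxide gives two acetal ethers that direct the next metalation and are removed together at the end.

Step 2
Reactants: 2 1,3-bis(methoxymethoxy)benzene; 3 prenyl bromide (1-bromo-3-methylbut-2-ene)
Product: 5 1,3-bis(methoxymethoxy)-2-(3-methylbut-2-en-1-yl)benzene, via aryllithium 4 (not isolated)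
Conditions: n-BuLi (1.1 equiv), THF, 0 °C → rt; then CuI (10 mol %), 3 (1.2 equiv), −78 °C → rt
Reagents that add atoms: n-butyllithium CCCC[Li] (its lithium stays in intermediate 4 only)
Why: Directed ortho-metalation removes the doubly activated proton between the two MOM ethers and copper-assisted SN2 alkylation with the primary allylic bromide gives the linear prenyl group.

Step 3
Reactants: 5 1,3-bis(methoxymethoxy)-2-(3-methylbut-2-en-1-yl)benzene
Product: 7 3,5-bis(methoxymethoxy)-4-(3-methylbut-2-en-1-yl)phenol, via arylboronate 6 (not isolated)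
Conditions: [Ir(cod)OMe]2 (1.5 mol %), dtbpy (3 mol %), B2pin2 (0.7 equiv), THF, 70 °C; then aq. NaOH, H2O2, 0 °C → rt
Reagents that add atoms: hydrogen peroxide OO; bis(pinacolato)diboron CC1(C)OB(OC1(C)C)B1OC(C)(C)C(C)(C)O1 (its boryl group stays in intermediate 6 only)
Why: Sterically governed iridium-catalysed aromatic C–H borylation takes the only C–H without an ortho substituent (meta to both ethers, the hindered trisubstituted alkene being left alone) and boronate oxidation in the same pot gives the third oxygen as the single free hydroxyl.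

Step 4
Reactants: 7 3,5-bis(methoxymethoxy)-4-(3-methylbut-2-en-1-yl)phenol
Product: 9 2,6-dibromo-3,5-bis(methoxymethoxy)-4-(3-methylbut-2-en-1-yl)phenol, via monobromophenol 8 (not isolated)
Conditions: NBS (2.05 equiv), CH2Cl2, −78 → −20 °C
Reagents that add atoms: N-bromosuccinimide O=C1CCC(=O)N1Br
Why: Electrophilic aromatic bromination of the phloroglucinol-type phenol at its two equivalent free positions (ortho to OH, para to OMOM) is far faster at low temperature than attack on the alkene.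

Step 5
Reactants: 9 2,6-dibromo-3,5-bis(methoxymethoxy)-4-(3-methylbut-2-en-1-yl)phenol; 10 maleic anhydride
Product: 13 rac-8-bromo-5,7-bis(methoxymethoxy)-6-(3-methylbut-2-en-1-yl)-4-oxo-3,4-dihydro-2H-chromene-2-carboxylic acid, via dilithio phenoxide 11 (not isolated), via aroylacrylic acid 12 (not isolated)
Conditions: n-BuLi (2.1 equiv), THF, −78 °C; cannulate into 10 (1.5 equiv), THF, −78 °C; then H2O, rt; aq. HCl to pH 3, 0 °C
Reagents that add atoms: n-butyllithium CCCC[Li] (its lithium stays in intermediate 11 only)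
Why: After phenoxide formation a single bromine–lithium exchange (a second one on the dianion is disfavoured) gives an aryllithium that opens the anhydride by 1,2-addition, and the neighbouring phenoxide closes ring C by 6-endo oxa-Michael addition, so the ring oxygen is necessarily the one flanked by the ketone carbon and the remaining bromine.

Step 6
Reactants: 14 4-iodophenol
Product: 15 1-iodo-4-(methoxymethoxy)benzene
Conditions: NaH (1.2 equiv), MOMCl (1.2 equiv), DMF, 0 °C → rt
Reagents that add atoms: chloromethyl methyl ether COCCl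
Why: O-alkylation masks the phenol, which would otherwise be deprotonated by the carbonate base of step 7 and slow the nickel insertion.

Step 7
Reactants: 13 rac-8-bromo-5,7-bis(methoxymethoxy)-6-(3-methylbut-2-en-1-yl)-4-oxo-3,4-dihydro-2H-chromene-2-carboxylic acid; 15 1-iodo-4-(methoxymethoxy)benzene
Product: 16 (2S)-8-bromo-5,7-bis(methoxymethoxy)-2-[4-(methoxymethoxy)phenyl]-6-(3-methylbut-2-en-1-yl)-2,3-dihydro-4H-chromen-4-one
Conditions: Ir[dF(CF3)ppy]2(dtbbpy)PF6 (2 mol %), NiCl2·glyme (10 mol %), chiral cyano-bis(oxazoline) ligand [2,2-bis(4-aryl-4,5-dihydrooxazol-2-yl)acetonitrile, one antipode] (12 mol %), Cs2CO3 (1.5 equiv), 15 (1.5 equiv), DME, blue LEDs, 25 °C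
Reagents that add atoms: none
Why: Proposed new method: the excited iridium photocatalyst oxidises the caesium carboxylate of 13 and loss of CO2 gives a planar α-aryloxy C2 radical in which both enantiomers of 13 converge, while zerovalent nickel carrying the chiral ligand inserts into the unhindered C–I bond of 15 much faster than into the di-ortho-substituted electron-rich C8–Br bond, captures the radical and forms the C2–C1′ bond by reductive elimination from trivalent nickel with the ligand choosing the face (2S); the closest known reaction types are the racemic nickel/photoredox decarboxylative arylation of α-oxy acids and its enantioconvergent version for α-amino acids with this ligand class.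

Step 8
Reactants: 17 methyl (2S)-oxirane-2-carboxylate
Product: 19 2-[(2S)-oxiran-2-yl]propan-2-ol, via epoxy ketone 18 (not isolated)
Conditions: MeMgBr (2.2 equiv), THF, −78 → −30 °C; then H2O
Reagents that add atoms: methylmagnesium bromide C[Mg]Br
Why: Double Grignard addition to the ester is faster at low temperature than opening of the epoxide and does not touch the stereocentre, whose descriptor stays S.

Step 9
Reactants: 16 (2S)-8-bromo-5,7-bis(methoxymethoxy)-2-[4-(methoxymethoxy)phenyl]-6-(3-methylbut-2-en-1-yl)-2,3-dihydro-4H-chromen-4-one; 19 2-[(2S)-oxiran-2-yl]propan-2-ol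
Product: 21 (2S)-8-[(2S)-2,3-dihydroxy-3-methylbutyl]-5,7-bis(methoxymethoxy)-2-[4-(methoxymethoxy)phenyl]-6-(3-methylbut-2-en-1-yl)-2,3-dihydro-4H-chromen-4-one, via iodohydrin 20 (not isolated)
Conditions: NiBr2·glyme (10 mol %), 2,2′-bipyridine (10 mol %), NaI (25 mol %), Et3N·HCl (1.2 equiv), Mn powder (2 equiv), 19 (1.5 equiv), DMPU, 25 → 40 °C
Reagents that add atoms: sodium iodide [Na+].[I-] (its iodine stays in intermediate 20 only)
Why: In this nickel-catalysed reductive cross-electrophile coupling of an aryl bromide with an epoxide under iodide co-catalysis, iodide opens the epoxide at CH2 to iodohydrin 20, whose primary alkyl radical is captured by the arylnickel species to forge C8–CH2, and the carbinol centre is never involved and stays S.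

Step 10
Reactants: 21 (2S)-8-[(2S)-2,3-dihydroxy-3-methylbutyl]-5,7-bis(methoxymethoxy)-2-[4-(methoxymethoxy)phenyl]-6-(3-methylbut-2-en-1-yl)-2,3-dihydro-4H-chromen-4-one
Product: 22 (2S)-8-[(2S)-2,3-dihydroxy-3-methylbutyl]-5,7-dihydroxy-2-(4-hydroxyphenyl)-6-(3-methylbut-2-en-1-yl)-2,3-dihydro-4H-chromen-4-one
Conditions: HCl (1.25 M in MeOH), 40 °C
Reagents that add atoms: none
Why: Acid-catalysed acetal exchange with methanol removes the three MOM ethers under conditions mild enough to spare the prenyl group, the diol and the C2 centre (no base, so no retro-oxa-Michael opening).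

**Compound list**
1 | resorcinol | Oc1cccc(O)c1 | starting material
2 | 1,3-bis(methoxymethoxy)benzene | COCOc1cccc(OCOC)c1 | intermediate
3 | prenyl bromide (1-bromo-3-methylbut-2-ene) | CC(C)=CCBr | starting material
4 | [2,6-bis(methoxymethoxy)phenyl]lithium | [Li]c1c(OCOC)cccc1OCOC | intermediate
5 | 1,3-bis(methoxymethoxy)-2-(3-methylbut-2-en-1-yl)benzene | CC(C)=CCc1c(OCOC)cccc1OCOC | intermediate
6 | 2-[3,5-bis(methoxymethoxy)-4-(3-methylbut-2-en-1-yl)phenyl]-4,4,5,5-tetramethyl-1,3,2-dioxaborolane | CC(C)=CCc1c(OCOC)cc(B2OC(C)(C)C(C)(C)O2)cc1OCOC | intermediate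
7 | 3,5-bis(methoxymethoxy)-4-(3-methylbut-2-en-1-yl)phenol | CC(C)=CCc1c(OCOC)cc(O)cc1OCOC | intermediate
8 | 2-bromo-3,5-bis(methoxymethoxy)-4-(3-methylbut-2-en-1-yl)phenol | CC(C)=CCc1c(OCOC)cc(O)c(Br)c1OCOC | intermediate
9 | 2,6-dibromo-3,5-bis(methoxymethoxy)-4-(3-methylbut-2-en-1-yl)phenol | CC(C)=CCc1c(OCOC)c(Br)c(O)c(Br)c1OCOC | intermediate
10 | maleic anhydride (furan-2,5-dione) | O=C1OC(=O)C=C1 | starting material
11 | lithium 2-bromo-6-lithio-3,5-bis(methoxymethoxy)-4-(3-methylbut-2-en-1-yl)phenolate | [Li]Oc1c([Li])c(OCOC)c(CC=C(C)C)c(OCOC)c1Br | intermediate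
12 | (2Z)-4-[3-bromo-2-hydroxy-4,6-bis(methoxymethoxy)-5-(3-methylbut-2-en-1-yl)phenyl]-4-oxobut-2-enoic acid (dilithium salt in the flask) | OC(=O)/C=C\C(=O)c1c(O)c(Br)c(OCOC)c(CC=C(C)C)c1OCOC | intermediate
13 | rac-8-bromo-5,7-bis(methoxymethoxy)-6-(3-methylbut-2-en-1-yl)-4-oxo-3,4-dihydro-2H-chromene-2-carboxylic acid | OC(=O)C1CC(=O)c2c(OCOC)c(CC=C(C)C)c(OCOC)c(Br)c2O1 | intermediate
14 | 4-iodophenol | Oc1ccc(I)cc1 | starting material
15 | 1-iodo-4-(methoxymethoxy)benzene | COCOc1ccc(I)cc1 | intermediate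
16 | (2S)-8-bromo-5,7-bis(methoxymethoxy)-2-[4-(methoxymethoxy)phenyl]-6-(3-methylbut-2-en-1-yl)-2,3-dihydro-4H-chromen-4-one | CC(C)=CCc1c(OCOC)c(Br)c2c(c1OCOC)C(=O)C[C@@H](c1ccc(OCOC)cc1)O2 | intermediate
17 | methyl (2S)-oxirane-2-carboxylate (methyl (S)-glycidate) | COC(=O)[C@@H]1CO1 | starting material
18 | 1-[(2S)-oxiran-2-yl]ethan-1-one | CC(=O)[C@@H]1CO1 | intermediate
19 | 2-[(2S)-oxiran-2-yl]propan-2-ol | CC(C)(O)[C@@H]1CO1 | intermediate
20 | (2R)-1-iodo-3-methylbutane-2,3-diol (same spatial arrangement as 19; the descriptor changes because CH2I outranks the carbinol carbon) | CC(C)(O)[C@@H](O)CI | intermediate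
21 | (2S)-8-[(2S)-2,3-dihydroxy-3-methylbutyl]-5,7-bis(methoxymethoxy)-2-[4-(methoxymethoxy)phenyl]-6-(3-methylbut-2-en-1-yl)-2,3-dihydro-4H-chromen-4-one | CC(C)=CCc1c(OCOC)c(C[C@H](O)C(C)(C)O)c2c(c1OCOC)C(=O)C[C@@H](c1ccc(OCOC)cc1)O2 | intermediate
22 | (2S)-8-[(2S)-2,3-dihydroxy-3-methylbutyl]-5,7-dihydroxy-2-(4-hydroxyphenyl)-6-(3-methylbut-2-en-1-yl)-2,3-dihydro-4H-chromen-4-one | CC(C)=CCc1c(O)c(C[C@H](O)C(C)(C)O)c2c(c1O)C(=O)C[C@@H](c1ccc(O)cc1)O2 | target

**Step count and risks**

Total step count: 10. Longest linear sequence: 8 (steps 1, 2, 3, 4, 5, 7, 9, 10); steps 6 and 8 are side branches.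

Steps most likely to fail:

Step 7. The C2–nickel species can lose a β-hydrogen to give the chromone, the face selectivity on an α-aryloxy radical is untested, and the C8–Br bond may not stay fully inert. The fallback sets out from 13 and 15 and comes back at 16. Photochemical decarboxylative desaturation of 13 (9-mesityl-10-methylacridinium tetrafluoroborate, Co(dmgH)2(py)Cl, MeCN, blue LEDs) gives 8-bromo-5,7-bis(methoxymethoxy)-6-(3-methylbut-2-en-1-yl)-4H-chromen-4-one F1. Borylation of 15 (Pd(OAc)2, XPhos, B2(OH)4, KOAc, EtOH, 80 °C) gives [4-(methoxymethoxy)phenyl]boronic acid F2. Redox-neutral asymmetric conjugate addition of F2 to F1 under divalent-palladium catalysis (Pd(TFA)2, the t-BuPyOx antipode that gives 2S, NH4PF6, H2O, ClCH2CH2Cl, 60 °C) leaves the aryl bromide alone and gives 16.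

Step 9. The aryl bromide carries two ortho oxygen substituents, so nickel insertion and radical capture may be slow and the iodohydrin may dimerise or be reduced instead. The fallback sets out from 9 and 19 and comes back at 22; it puts the side chain on by two-electron chemistry before ring C is made.
- Silylation of 19 (TMSCl, imidazole, CH2Cl2) gives trimethyl({2-[(2S)-oxiran-2-yl]propan-2-yl}oxy)silane F3.
- The dilithio phenoxide 11, made from 9 as in step 5, opens F3 at the terminal carbon (BF3·OEt2, THF, −78 °C) to give 2-bromo-6-[(2S)-2-hydroxy-3-methyl-3-(trimethylsilyloxy)butyl]-3,5-bis(methoxymethoxy)-4-(3-methylbut-2-en-1-yl)phenol F4.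
- 2,2-Dimethoxypropane and PPTS in acetone remove the silyl group and close the acetonide 2-bromo-3,5-bis(methoxymethoxy)-4-(3-methylbut-2-en-1-yl)-6-{[(4S)-2,2,5,5-tetramethyl-1,3-dioxolan-4-yl]methyl}phenol F5.
- n-BuLi (2.1 equiv, THF, −78 °C) turns F5 into lithium 2-lithio-3,5-bis(methoxymethoxy)-4-(3-methylbut-2-en-1-yl)-6-{[(4S)-2,2,5,5-tetramethyl-1,3-dioxolan-4-yl]methyl}phenolate F6.
- F6 opens 10 to (2Z)-4-[2-hydroxy-4,6-bis(methoxymethoxy)-5-(3-methylbut-2-en-1-yl)-3-{[(4S)-2,2,5,5-tetramethyl-1,3-dioxolan-4-yl]methyl}phenyl]-4-oxobut-2-enoic acid F7.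
- F7 closes in the flask to 5,7-bis(methoxymethoxy)-6-(3-methylbut-2-en-1-yl)-4-oxo-8-{[(4S)-2,2,5,5-tetramethyl-1,3-dioxolan-4-yl]methyl}-3,4-dihydro-2H-chromene-2-carboxylic acid F8 (both C2 epimers).
- The conditions of step 7 with 15, now with no aryl bromide present, give (2S)-5,7-bis(methoxymethoxy)-2-[4-(methoxymethoxy)phenyl]-6-(3-methylbut-2-en-1-yl)-8-{[(4S)-2,2,5,5-tetramethyl-1,3-dioxolan-4-yl]methyl}-2,3-dihydro-4H-chromen-4-one F9.
- Methanolic HCl as in step 10 removes the acetonide and the MOM ethers to give 22.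

Step 5. The aryllithium may add twice or in conjugate fashion to the anhydride. The fallback sets out from 9 and comes back at 13. The dilithio phenoxide 11 is acylated with N-methoxy-N-methylacetamide (THF, −78 → 0 °C) to give 1-[3-bromo-2-hydroxy-4,6-bis(methoxymethoxy)-5-(3-methylbut-2-en-1-yl)phenyl]ethan-1-one F10. Aldol condensation with glyoxylic acid monohydrate (KOH, MeOH/H2O, 0 °C → rt) gives (2E)-4-[3-bromo-2-hydroxy-4,6-bis(methoxymethoxy)-5-(3-methylbut-2-en-1-yl)phenyl]-4-oxobut-2-enoic acid F11. Bringing the solution to pH 6–7 lets the phenol close by oxa-Michael addition to 13.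

**Further compounds**
F1 | step 7 | 8-bromo-5,7-bis(methoxymethoxy)-6-(3-methylbut-2-en-1-yl)-4H-chromen-4-one | O=c1ccoc2c(Br)c(OCOC)c(CC=C(C)C)c(OCOC)c12
F2 | step 7 | [4-(methoxymethoxy)phenyl]boronic acid | COCOc1ccc(B(O)O)cc1
F3 | step 9 | trimethyl({2-[(2S)-oxiran-2-yl]propan-2-yl}oxy)silane | C[Si](C)(C)OC(C)(C)[C@@H]1CO1
F4 | step 9 | 2-bromo-6-[(2S)-2-hydroxy-3-methyl-3-(trimethylsilyloxy)butyl]-3,5-bis(methoxymethoxy)-4-(3-methylbut-2-en-1-yl)phenol | CC(C)=CCc1c(OCOC)c(Br)c(O)c(C[C@H](O)C(C)(C)O[Si](C)(C)C)c1OCOC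
F5 | step 9 | 2-bromo-3,5-bis(methoxymethoxy)-4-(3-methylbut-2-en-1-yl)-6-{[(4S)-2,2,5,5-tetramethyl-1,3-dioxolan-4-yl]methyl}phenol | CC(C)=CCc1c(OCOC)c(Br)c(O)c(C[C@@H]2OC(C)(C)OC2(C)C)c1OCOC
F6 | step 9 | lithium 2-lithio-3,5-bis(methoxymethoxy)-4-(3-methylbut-2-en-1-yl)-6-{[(4S)-2,2,5,5-tetramethyl-1,3-dioxolan-4-yl]methyl}phenolate | [Li]Oc1c([Li])c(OCOC)c(CC=C(C)C)c(OCOC)c1C[C@@H]2OC(C)(C)OC2(C)C
F7 | step 9 | (2Z)-4-[2-hydroxy-4,6-bis(methoxymethoxy)-5-(3-methylbut-2-en-1-yl)-3-{[(4S)-2,2,5,5-tetramethyl-1,3-dioxolan-4-yl]methyl}phenyl]-4-oxobut-2-enoic acid | OC(=O)/C=C\C(=O)c1c(O)c(C[C@@H]2OC(C)(C)OC2(C)C)c(OCOC)c(CC=C(C)C)c1OCOC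
F8 | step 9 | 5,7-bis(methoxymethoxy)-6-(3-methylbut-2-en-1-yl)-4-oxo-8-{[(4S)-2,2,5,5-tetramethyl-1,3-dioxolan-4-yl]methyl}-3,4-dihydro-2H-chromene-2-carboxylic acid | OC(=O)C1CC(=O)c2c(OCOC)c(CC=C(C)C)c(OCOC)c(C[C@@H]3OC(C)(C)OC3(C)C)c2O1
F9 | step 9 | (2S)-5,7-bis(methoxymethoxy)-2-[4-(methoxymethoxy)phenyl]-6-(3-methylbut-2-en-1-yl)-8-{[(4S)-2,2,5,5-tetramethyl-1,3-dioxolan-4-yl]methyl}-2,3-dihydro-4H-chromen-4-one | CC(C)=CCc1c(OCOC)c(C[C@@H]3OC(C)(C)OC3(C)C)c2c(c1OCOC)C(=O)C[C@@H](c1ccc(OCOC)cc1)O2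
F10 | step 5 | 1-[3-bromo-2-hydroxy-4,6-bis(methoxymethoxy)-5-(3-methylbut-2-en-1-yl)phenyl]ethan-1-one | CC(=O)c1c(O)c(Br)c(OCOC)c(CC=C(C)C)c1OCOC
F11 | step 5 | (2E)-4-[3-bromo-2-hydroxy-4,6-bis(methoxymethoxy)-5-(3-methylbut-2-en-1-yl)phenyl]-4-oxobut-2-enoic acid | OC(=O)/C=C/C(=O)c1c(O)c(Br)c(OCOC)c(CC=C(C)C)c1OCOC
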